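**Plan**

- The target, 2-(3,4-dimethoxyphenyl)-3-hydroxy-7-(prenyloxy)-4H-chromen-4-one, is an achiral flavonol. The retrosynthesis cuts, in order, the acetal O–CH2 bond of a 3-O-MOM ether, the aryl C7–O bond of the prenyl ether, the aryl O1–C8a bond of ring C, and the C3–C4 bond.
- Enabling feature: on ring A, O1–C8a lies ortho and the C7–O bond para to the C4 carbonyl, so both aryl C–O bonds can be made by displacing the fluorides of a 2,4-difluorobenzoyl unit.
- Forward: bromoketone 1 is taken through formate 2 and ketol 3 to MOM ether 4, whose lithium enolate is C-acylated with 2,4-difluorobenzoyl chloride 5 to give diketone 6 (C3–C4 bond).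
- Ring C then closes by intramolecular O-arylation at the ortho fluoride (6 to chromone 7); rings A and B are bought intact.
- The surviving C7 fluoride is exchanged for the alkoxide of prenol 8 (giving 9), and the MOM group is removed to give target 10.
- Stereochemistry: the target has no stereocentre; the one racemic centre of 6 becomes sp2 on cyclisation.

Key step: step 4

Remark: the enolates and the alkoxide generated by deprotonation with LiN(SiMe3)2, K2CO3 or NaH are regarded as salts of the numbered compounds that react in situ; the formate ester of step 1 is the only covalently distinct intermediate that is not isolated.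

**Route**

Step 1
Reactants: 1 2-bromo-1-(3,4-dimethoxyphenyl)ethanone
Product: 3 2-hydroxy-1-(3,4-dimethoxyphenyl)ethanone, via formate ester 2 (not isolated)
Conditions: HCO2Na (3 equiv), EtOH/H2O 4:1, reflux
Reagents that add atoms: sodium formate (HCO2Na), O=C[O-].[Na+]
Why: SN2 displacement of the phenacyl bromide by formate followed by hydrolysis of the labile formate ester in the same pot should deliver the ketol while avoiding the aldol and Favorskii-type side reactions of direct hydroxide treatment.

Step 2
Reactants: 3 2-hydroxy-1-(3,4-dimethoxyphenyl)ethanone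
Product: 4 1-(3,4-dimethoxyphenyl)-2-(methoxymethoxy)ethanone
Conditions: MOMCl, i-Pr2NEt, CH2Cl2, 0 °C → rt
Reagents that add atoms: chloromethyl methyl ether (MOMCl), COCCl
Why: Standard MOM protection (O-alkylation of a primary alcohol with an α-chloro ether under amine base) masks the hydroxyl as a base-stable acetal that should survive the enolate chemistry and both fluoride displacements.

Step 3
Reactants: 4 1-(3,4-dimethoxyphenyl)-2-(methoxymethoxy)ethanone; 5 2,4-difluorobenzoyl chloride
Product: 6 rac-1-(2,4-difluorophenyl)-3-(3,4-dimethoxyphenyl)-2-(methoxymethoxy)propane-1,3-dione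
Conditions: 4 (2.0 equiv), LiN(SiMe3)2 (2.1 equiv), toluene/THF, −78 °C; then 5 (1.0 equiv), −78 → 0 °C; aq. NH4Cl
Reagents that add atoms: none
Why: Claisen-type C-acylation of a preformed, chelated lithium enolate of the α-alkoxy ketone with an acid chloride in a weakly coordinating medium should favour the carbon terminus, and the second equivalent of enolate deprotonates the more acidic diketone so that over-acylation is suppressed (the excess of 4 is recoverable).

Step 4
Reactants: 6 rac-1-(2,4-difluorophenyl)-3-(3,4-dimethoxyphenyl)-2-(methoxymethoxy)propane-1,3-dione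
Product: 7 2-(3,4-dimethoxyphenyl)-7-fluoro-3-(methoxymethoxy)-4H-chromen-4-one
Conditions: K2CO3 (2 equiv), DMF (0.05 M), 60 °C
Reagents that add atoms: none
Why: K2CO3 deprotonates the central carbon of the diketone, and the enolate oxygen on the dimethoxybenzoyl side adds to the fluorine-bearing carbon ortho to the other ketone, giving a Meisenheimer adduct stabilised by that carbonyl, from which fluoride is expelled to give the chromone. The closest known reaction type is the base-mediated intramolecular SNAr O-arylation of 1-(2-halophenyl)-1,3-diketones to 4H-chromen-4-ones. Ring C closes in a six-membered mode by forming O1–C8a (6-exo-trig with respect to the C8a–C8 π bond of the arene). No stereocentre is created, and the racemic carbinol-type carbon of 6 becomes the sp2 C3 of the chromone with its oxygen already in place as the MOM enol ether. The step needs O- over C-arylation and ortho over para displacement: the enolate carbon could reach the ring only through a four-membered transition state, and the para fluoride is out of reach of the tethered oxygen. At this dilution the para fluoride should therefore survive as the C7 handle for step 5.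

Step 5
Reactants: 7 2-(3,4-dimethoxyphenyl)-7-fluoro-3-(methoxymethoxy)-4H-chromen-4-one; 8 3-methylbut-2-en-1-ol (prenol)
Product: 9 2-(3,4-dimethoxyphenyl)-3-(methoxymethoxy)-7-[(3-methylbut-2-en-1-yl)oxy]-4H-chromen-4-one
Conditions: 8 (1.5 equiv), NaH (1.4 equiv), THF/DMF, 0 °C; then 7, 0 °C → rt
Reagents that add atoms: none
Why: Intermolecular SNAr (addition–elimination): the C7 fluoride is para to the C4 carbonyl, so the sodium alkoxide of 8 should add at C7 to a carbonyl-stabilised Meisenheimer adduct and expel fluoride, while the MOM group prevents formation of a deactivating 3-olate.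

Step 6
Reactants: 9 2-(3,4-dimethoxyphenyl)-3-(methoxymethoxy)-7-[(3-methylbut-2-en-1-yl)oxy]-4H-chromen-4-one
Product: 10 2-(3,4-dimethoxyphenyl)-3-hydroxy-7-[(3-methylbut-2-en-1-yl)oxy]-4H-chromen-4-one
Conditions: HCl (0.5 M in MeOH, catalytic), MeOH/CH2Cl2, 0 °C → rt
Reagents that add atoms: none
Why: Acid-catalysed transacetalisation of the MOM ether with methanol (MOM cleavage) should be fast at the 3-oxygen, a good leaving group flanked by the C4 carbonyl, under conditions dilute and cold enough to leave the aryl prenyl ether and its trisubstituted alkene untouched.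

**Compound list**

1 | 2-bromo-1-(3,4-dimethoxyphenyl)ethanone | COc1ccc(C(=O)CBr)cc1OC | starting material
2 | 2-(3,4-dimethoxyphenyl)-2-oxoethyl formate | COc1ccc(C(=O)COC=O)cc1OC | intermediate
3 | 2-hydroxy-1-(3,4-dimethoxyphenyl)ethanone | COc1ccc(C(=O)CO)cc1OC | intermediate
4 | 1-(3,4-dimethoxyphenyl)-2-(methoxymethoxy)ethanone | COCOCC(=O)c1ccc(OC)c(OC)c1 | intermediate
5 | 2,4-difluorobenzoyl chloride | O=C(Cl)c1ccc(F)cc1F | starting material
6 | rac-1-(2,4-difluorophenyl)-3-(3,4-dimethoxyphenyl)-2-(methoxymethoxy)propane-1,3-dione | COCOC(C(=O)c1ccc(OC)c(OC)c1)C(=O)c1ccc(F)cc1F | intermediate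
7 | 2-(3,4-dimethoxyphenyl)-7-fluoro-3-(methoxymethoxy)-4H-chromen-4-one | COCOc1c(-c2ccc(OC)c(OC)c2)oc2cc(F)ccc2c1=O | intermediate
8 | 3-methylbut-2-en-1-ol (prenol) | CC(C)=CCO | starting material
9 | 2-(3,4-dimethoxyphenyl)-3-(methoxymethoxy)-7-[(3-methylbut-2-en-1-yl)oxy]-4H-chromen-4-one | COCOc1c(-c2ccc(OC)c(OC)c2)oc2cc(OCC=C(C)C)ccc2c1=O | intermediate
10 | 2-(3,4-dimethoxyphenyl)-3-hydroxy-7-[(3-methylbut-2-en-1-yl)oxy]-4H-chromen-4-one | COc1ccc(-c2oc3cc(OCC=C(C)C)ccc3c(=O)c2O)cc1OC | target

Total step count: 6. Longest linear sequence: 6 steps (1 → 10).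

**Steps most likely to fail**

Step 5. Conjugate addition of the alkoxide at C2 with opening of the pyranone ring may outrun fluoride displacement at the only moderately activated C7. The fallback separates aryl C–O formation from prenyl attachment and sets out from 7. Treatment with acetohydroxamic acid and K2CO3 in DMSO at 80 °C (SNAr by the weakly basic hydroxamate, then Lossen-type fragmentation) should give 2-(3,4-dimethoxyphenyl)-7-hydroxy-3-(methoxymethoxy)-4H-chromen-4-one F1. Williamson alkylation of this phenol with prenyl bromide and K2CO3 in acetone then returns to the route at 9.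

Step 6. Acid-promoted ionisation of the allylic aryl ether, or Markovnikov addition of methanol to the alkene, may compete with acetal cleavage. The fallback removes the MOM group before any prenyl group is present and sets out from 7. Compound 7 is converted as above into 2-(3,4-dimethoxyphenyl)-7-hydroxy-3-(methoxymethoxy)-4H-chromen-4-one F1, which is deprotected with methanolic HCl at 40 °C to 2-(3,4-dimethoxyphenyl)-3,7-dihydroxy-4H-chromen-4-one F2. The 7-hydroxyl, conjugated to the C4 carbonyl, is the more acidic, whereas the 3-hydroxyl is hydrogen-bonded to that carbonyl. One equivalent of prenyl bromide with K2CO3 in DMF at 0 °C → rt should therefore alkylate O7 selectively and reach the route again at 10.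

Step 3. O-acylation of the enolate, or a second acylation of the product, may compete with C-acylation. The fallback builds the same C3–C4 bond at the alcohol oxidation level and sets out from 4. Aldol addition of its lithium enolate (LiN(SiMe3)2, THF, −78 °C) to 2,4-difluorobenzaldehyde should give 3-(2,4-difluorophenyl)-1-(3,4-dimethoxyphenyl)-3-hydroxy-2-(methoxymethoxy)propan-1-one F3 as a diastereomer mixture of no consequence. Oxidation with Dess–Martin periodinane (NaHCO3, CH2Cl2) then rejoins the route at 6.

**Further compounds**

F1 | step 5 | 2-(3,4-dimethoxyphenyl)-7-hydroxy-3-(methoxymethoxy)-4H-chromen-4-one | COCOc1c(-c2ccc(OC)c(OC)c2)oc2cc(O)ccc2c1=O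
F2 | step 6 | 2-(3,4-dimethoxyphenyl)-3,7-dihydroxy-4H-chromen-4-one | COc1ccc(-c2oc3cc(O)ccc3c(=O)c2O)cc1OC
F3 | step 3 | 3-(2,4-difluorophenyl)-1-(3,4-dimethoxyphenyl)-3-hydroxy-2-(methoxymethoxy)propan-1-one | COCOC(C(O)c1ccc(F)cc1F)C(=O)c1ccc(OC)c(OC)c1
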